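**Retrosynthetic overview**
1. The tetralin ring (the only ring formed) is closed last: the C1–C8a aryl–benzyl bond comes from an intramolecular Friedel–Crafts attack on a para-quinone methide generated from the C2-symmetric diol 8, with C1 set by the two existing centers.
2. Diol 8 comes from bis-imide 7 by one hydride reduction that removes both auxiliaries and both phenol pivalates.
3. The central C2–C3 bond (lignan 8–8') of 7 is made by oxidative homocoupling of two identical chiral imide enolates, α-carbon to α-carbon, after one-electron oxidation reverses the polarity of the enolate carbon; both stereocenters are set here.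
4. Imide 5 comes from dihydrosinapic acid 2 (from sinapic acid 1) and (S)-4-isopropyloxazolidin-2-one 3.

Assumption: the SMILES is read as the all-trans (1S,2R,3R) isomer (tetralin numbering, aryl at C1), i.e. (+)-lyoniresinol; sinapic acid and the valine-derived oxazolidinone are taken as commercial.

**Step 1**
Reactants: 1 sinapic acid
Product: 2 3-(4-hydroxy-3,5-dimethoxyphenyl)propanoic acid
Conditions: H2 (1 atm), 10% Pd/C, MeOH, rt
Reagents that add atoms: none
Why: Heterogeneous catalytic hydrogenation saturates the cinnamic C=C bond selectively and leaves the arene, phenol and acid untouched; no stereocenter is formed.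

**Step 2**
Reactants: 2 3-(4-hydroxy-3,5-dimethoxyphenyl)propanoic acid; 3 (S)-4-isopropyl-1,3-oxazolidin-2-one
Product: 5 (S)-3-{3-[3,5-dimethoxy-4-(pivaloyloxy)phenyl]propanoyl}-4-isopropyl-1,3-oxazolidin-2-one, via mixed pivalic anhydride 4 (not isolated)
Conditions: PivCl (2.3 equiv), Et3N (4 equiv), DMAP (0.05 equiv), THF, −20 → 0 °C; then LiCl (1.1 equiv), 3 (1.0 equiv), rt
Reagents that add atoms: pivaloyl chloride, CC(C)(C)C(=O)Cl
Why: Mixed-anhydride N-acylation of an Evans oxazolidinone (LiCl/Et3N variant): PivCl converts the carboxylate into anhydride 4 within minutes and, in excess, caps the hindered phenol as its pivalate, after which the LiCl-activated oxazolidinone attacks the less hindered carbonyl of 4; the only stereocenter is carried in from 3.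

**Step 3**
Reactants: 5 (S)-3-{3-[3,5-dimethoxy-4-(pivaloyloxy)phenyl]propanoyl}-4-isopropyl-1,3-oxazolidin-2-one (two molecules)
Product: 7 (4S,4'S)-3,3'-{(2R,3R)-2,3-bis[3,5-dimethoxy-4-(pivaloyloxy)benzyl]butanedioyl}bis(4-isopropyl-1,3-oxazolidin-2-one), via lithium Z-enolate 6 (not isolated)
Conditions: LiN(i-Pr)2 (1.1 equiv), THF, −78 °C; TiCl4 (1.1 equiv, CH2Cl2 solution), −78 °C → rt; aq NH4Cl
Reagents that add atoms: none
Why: Oxidative homocoupling of a chiral imide enolate: one-electron oxidation of chelated Z-enolate 6 by TiCl4 (tetravalent titanium reduced to trivalent titanium) turns its nucleophilic α-carbon into an electrophilic, enolonium-type partner that bonds to the α-carbon of a second enolate, each carbon reacting on the face anti to the isopropyl group of its (S)-auxiliary (same sense as Evans alkylation), which sets both new centers R in a matched C2-symmetric dimer, while the di-ortho-methoxy aryl pivalates are too hindered to acylate the enolate at −78 °C.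

**Step 4**
Reactants: 7 (4S,4'S)-3,3'-{(2R,3R)-2,3-bis[3,5-dimethoxy-4-(pivaloyloxy)benzyl]butanedioyl}bis(4-isopropyl-1,3-oxazolidin-2-one)
Product: 8 (2R,3R)-2,3-bis(4-hydroxy-3,5-dimethoxybenzyl)butane-1,4-diol
Conditions: LiAlH4 (4 equiv), THF, 0 °C → rt; then 1 M HCl to pH 3, EtOAc extraction
Reagents that add atoms: none
Why: Hydride reduction with LiAlH4 cleaves both exocyclic imide carbonyls to primary alcohols with release of the auxiliary and reduces both aryl pivalates to free phenols in the same operation; the two α-centers are not enolised under these conditions and stay R,R.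

**Step 5**
Reactants: 8 (2R,3R)-2,3-bis(4-hydroxy-3,5-dimethoxybenzyl)butane-1,4-diol
Product: 10 (1S,2R,3R)-1-(4-hydroxy-3,5-dimethoxyphenyl)-7-hydroxy-6,8-dimethoxy-1,2,3,4-tetrahydronaphthalene-2,3-dimethanol, via para-quinone methide 9 (not isolated)
Conditions: DDQ (0.95 equiv), TFA (5 equiv), CH2Cl2–(CF3)2CHOH (4:1), −20 → 0 °C; then aq NaHCO3
Reagents that add atoms: none
Why: DDQ dehydrogenates one 4-alkyl-2,6-dimethoxyphenol to quinone methide 9, which under acid undergoes an intramolecular Friedel–Crafts alkylation by the other ring at its carbon ortho to the side chain and para to a methoxy group (both such positions are equivalent) through a chair-like six-membered transition state with the aryl group and both hydroxymethyl groups pseudo-equatorial, which sets C1 as S (1,2-trans, all-trans), while capture by a side-chain hydroxyl is reversible in acid and C–C bond formation is not.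

**Compound list**
1 | sinapic acid, (E)-3-(4-hydroxy-3,5-dimethoxyphenyl)prop-2-enoic acid | COc1cc(/C=C/C(=O)O)cc(OC)c1O | starting material
2 | 3-(4-hydroxy-3,5-dimethoxyphenyl)propanoic acid (dihydrosinapic acid) | COc1cc(CCC(=O)O)cc(OC)c1O | intermediate
3 | (S)-4-isopropyl-1,3-oxazolidin-2-one | CC(C)[C@H]1COC(=O)N1 | starting material
4 | 3-[3,5-dimethoxy-4-(pivaloyloxy)phenyl]propanoic pivalic anhydride (not isolated) | COc1cc(CCC(=O)OC(=O)C(C)(C)C)cc(OC)c1OC(=O)C(C)(C)C | intermediate
5 | (S)-3-{3-[3,5-dimethoxy-4-(pivaloyloxy)phenyl]propanoyl}-4-isopropyl-1,3-oxazolidin-2-one | COc1cc(CCC(=O)N2[C@@H](C(C)C)COC2=O)cc(OC)c1OC(=O)C(C)(C)C | intermediate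
6 | lithium (Z)-enolate of 5, O–Li cis to the benzylic CH2 (not isolated) | [Li]O/C(=C\Cc1cc(OC)c(OC(=O)C(C)(C)C)c(OC)c1)N1[C@@H](C(C)C)COC1=O | intermediate
7 | (4S,4'S)-3,3'-{(2R,3R)-2,3-bis[3,5-dimethoxy-4-(pivaloyloxy)benzyl]butanedioyl}bis(4-isopropyl-1,3-oxazolidin-2-one) | CC(C)[C@H]1COC(=O)N1C(=O)[C@H](Cc1cc(OC)c(OC(=O)C(C)(C)C)c(OC)c1)[C@@H](Cc1cc(OC)c(OC(=O)C(C)(C)C)c(OC)c1)C(=O)N1[C@@H](C(C)C)COC1=O | intermediate
8 | (2R,3R)-2,3-bis(4-hydroxy-3,5-dimethoxybenzyl)butane-1,4-diol ((8R,8'R)-5,5'-dimethoxysecoisolariciresinol) | OC[C@H](Cc1cc(OC)c(O)c(OC)c1)[C@@H](Cc1cc(OC)c(O)c(OC)c1)CO | intermediate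
9 | 4-[(2R,3R)-4-hydroxy-3-(4-hydroxy-3,5-dimethoxybenzyl)-2-(hydroxymethyl)butylidene]-2,6-dimethoxycyclohexa-2,5-dien-1-one (not isolated) | OC[C@H](C=C1C=C(OC)C(=O)C(OC)=C1)[C@@H](Cc1cc(OC)c(O)c(OC)c1)CO | intermediate
10 | (1S,2R,3R)-1-(4-hydroxy-3,5-dimethoxyphenyl)-7-hydroxy-6,8-dimethoxy-1,2,3,4-tetrahydronaphthalene-2,3-dimethanol, (+)-lyoniresinol | COc1cc([C@H]2c3c(cc(OC)c(O)c3OC)C[C@@H](CO)[C@@H]2CO)cc(OC)c1O | target

**Totals**
Total steps: 5. Longest linear sequence: 5 (1 → 2 → 5 → 7 → 8 → 10).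

**Steps most likely to fail, with fallbacks**

Step 3 (oxidative enolate dimerisation). The risks are attack of base, enolate or TiCl4 on the aryl pivalates, simple reprotonation back to 5, and incomplete diastereocontrol. The fallback replaces the acyl phenol protection by an inert ether; it sets out from 2 and comes back at 8. Compound 2 is O-benzylated (BnBr, NaOH, EtOH–H2O, reflux) to 3-(4-benzyloxy-3,5-dimethoxyphenyl)propanoic acid F1. F1 is attached to 3 (PivCl, Et3N, LiCl, THF) to give (S)-3-[3-(4-benzyloxy-3,5-dimethoxyphenyl)propanoyl]-4-isopropyl-1,3-oxazolidin-2-one F2. F2 is dimerised as in step 3 to (4S,4'S)-3,3'-[(2R,3R)-2,3-bis(4-benzyloxy-3,5-dimethoxybenzyl)butanedioyl]bis(4-isopropyl-1,3-oxazolidin-2-one) F3. LiAlH4 in THF then gives (2R,3R)-2,3-bis(4-benzyloxy-3,5-dimethoxybenzyl)butane-1,4-diol F4, and hydrogenolysis (H2, Pd/C, EtOAc–MeOH) gives 8.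

Step 4 (reduction of the hindered bis-imide). The risk is hydride attack on the ring carbonyl of the auxiliary instead of the exocyclic one, giving ring-opened amides. The fallback separates auxiliary removal from reduction; it sets out from 7 and comes back at 8. LiOH with H2O2 in THF–H2O at 0 °C (hydroperoxide attacks only the exocyclic carbonyl) gives (2R,3R)-2,3-bis[3,5-dimethoxy-4-(pivaloyloxy)benzyl]butanedioic acid F5. LiAlH4 in refluxing THF then reduces both acids and both pivalates to 8.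

Step 5 (oxidative cyclisation). The risks are further oxidation of the product phenols by DDQ, intermolecular quinone methide coupling, trifluoroacetylation and poor solubility of the tetraol. The fallback masks the diol and separates oxidation from cyclisation so that oxidant and product never meet; it sets out from 8 and comes back at 10. 2,2-Dimethoxypropane with pyridinium p-toluenesulfonate in acetone gives (5R,6R)-5,6-bis(4-hydroxy-3,5-dimethoxybenzyl)-2,2-dimethyl-1,3-dioxepane F6. Ag2O (0.6 equiv) in CH2Cl2 at rt, then filtration, gives the mono-quinone methide 4-{[(5R,6R)-6-(4-hydroxy-3,5-dimethoxybenzyl)-2,2-dimethyl-1,3-dioxepan-5-yl]methylidene}-2,6-dimethoxycyclohexa-2,5-dien-1-one F7, with unreacted F6 recycled. Catalytic BF3·OEt2 in CH2Cl2 at −40 °C closes the ring to the 2,3-bis(hydroxymethyl) isopropylidene acetal of lyoniresinol F8, and 80% aq AcOH at 40 °C releases 10.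

**Further compounds**
F1 | step 3 | 3-(4-benzyloxy-3,5-dimethoxyphenyl)propanoic acid | COc1cc(CCC(=O)O)cc(OC)c1OCc1ccccc1
F2 | step 3 | (S)-3-[3-(4-benzyloxy-3,5-dimethoxyphenyl)propanoyl]-4-isopropyl-1,3-oxazolidin-2-one | COc1cc(CCC(=O)N2[C@@H](C(C)C)COC2=O)cc(OC)c1OCc1ccccc1
F3 | step 3 | (4S,4'S)-3,3'-[(2R,3R)-2,3-bis(4-benzyloxy-3,5-dimethoxybenzyl)butanedioyl]bis(4-isopropyl-1,3-oxazolidin-2-one) | CC(C)[C@H]1COC(=O)N1C(=O)[C@H](Cc1cc(OC)c(OCc2ccccc2)c(OC)c1)[C@@H](Cc1cc(OC)c(OCc2ccccc2)c(OC)c1)C(=O)N1[C@@H](C(C)C)COC1=O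
F4 | step 3 | (2R,3R)-2,3-bis(4-benzyloxy-3,5-dimethoxybenzyl)butane-1,4-diol | OC[C@H](Cc1cc(OC)c(OCc2ccccc2)c(OC)c1)[C@@H](Cc1cc(OC)c(OCc2ccccc2)c(OC)c1)CO
F5 | step 4 | (2R,3R)-2,3-bis[3,5-dimethoxy-4-(pivaloyloxy)benzyl]butanedioic acid | OC(=O)[C@H](Cc1cc(OC)c(OC(=O)C(C)(C)C)c(OC)c1)[C@@H](Cc1cc(OC)c(OC(=O)C(C)(C)C)c(OC)c1)C(=O)O
F6 | step 5 | (5R,6R)-5,6-bis(4-hydroxy-3,5-dimethoxybenzyl)-2,2-dimethyl-1,3-dioxepane | CC1(C)OC[C@H](Cc2cc(OC)c(O)c(OC)c2)[C@@H](Cc2cc(OC)c(O)c(OC)c2)CO1
F7 | step 5 | 4-{[(5R,6R)-6-(4-hydroxy-3,5-dimethoxybenzyl)-2,2-dimethyl-1,3-dioxepan-5-yl]methylidene}-2,6-dimethoxycyclohexa-2,5-dien-1-one | CC1(C)OC[C@H](C=C2C=C(OC)C(=O)C(OC)=C2)[C@@H](Cc2cc(OC)c(O)c(OC)c2)CO1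
F8 | step 5 | (1S,2R,3R)-lyoniresinol 2,3-bis(hydroxymethyl) isopropylidene acetal | COc1cc([C@H]2c3c(cc(OC)c(O)c3OC)C[C@@H](COC(C)(C)O4)[C@@H]2C4)cc(OC)c1O
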